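**Retrosynthetic overview**

- The target **15** is a benzene ring (C1–C6) carrying CO2Me at C1, a free OH at C2, H at C3, OMe at C4, H at C5 and icosyl at C6. The strategy rests on the C2‑OH / C3‑H / C4‑OMe resorcinol monomethyl ether unit, which is what a vinylketene and an alkoxyalkyne give, the ketene oxygen becoming the phenol.
- Key disconnection: bonds C2–C3, C4–C5 and C1–C2 are cut, giving cyclobutenone **7** (supplies C2, C5, C6, C1 with ester and icosyl in place) and methoxyethyne **10** (supplies C3, C4). The benzene ring is the only ring and is formed in the last step.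
- **7** comes from chloride **6** by zinc dechlorination. **6** comes from a [2+2] cycloaddition of docos‑1‑yne **2** with chloro(methoxycarbonyl)ketene **5**, released by zinc from the trichloride **4**, itself made by chlorinating methyl malonyl chloride **3**.
- **2** comes from 1‑bromoicosane **1** and lithium acetylide; **10** comes from chloroacetaldehyde dimethyl acetal **8** and NaNH2.

Key step: step 6

Remark: the target has no stereocentre; **6**, **7**, **12** and **14** are racemic and their sp3 centres disappear on aromatisation. Reagents without a number are taken as commercial.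

**Step 1**
Reactants: 1 1-bromoicosane
Product: 2 docos-1-yne
Conditions: LiC≡CH·H2NCH2CH2NH2 (1.5 equiv), DMSO/THF, 10 °C → rt
Reagents that add atoms: lithium acetylide–ethylenediamine complex, [Li]C#C.NCCN
Why: SN2 alkylation of an acetylide by an unhindered primary bromide in a dipolar aprotic medium is the standard way to long-chain 1-alkynes; no stereocentre is formed.

**Step 2**
Reactants: 3 methyl malonyl chloride
Product: 4 methyl 2,2-dichloro-3-chloro-3-oxopropanoate
Conditions: SO2Cl2 (2.5 equiv), neat, 40 → 75 °C; distillation under reduced pressure
Reagents that add atoms: sulfuryl chloride, O=S(=O)(Cl)Cl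
Why: Electrophilic α-chlorination of a readily enolised malonyl derivative with SO2Cl2 should replace both C–H bonds while the acid chloride and the ester stay inert; no stereocentre is formed.

**Step 3**
Reactants: 4 methyl 2,2-dichloro-3-chloro-3-oxopropanoate; 2 docos-1-yne
Product: 6 methyl 1-chloro-2-icosyl-4-oxocyclobut-2-ene-1-carboxylate (racemic), via chloro(methoxycarbonyl)ketene 5 (not isolated)
Conditions: zinc–copper couple (1.6 equiv), Et2O/DME, 4 (1.5 equiv) added over 2 h, rt
Reagents that add atoms: none
Why: Zinc removes two chlorines from 4 to release the electrophilic chloroketene 5, which should undergo the ketene–alkyne [2+2] cycloaddition established for dichloroketene and alkylchloroketenes with terminal alkynes, the terminal alkyne carbon bonding to the ketene carbonyl carbon so that icosyl sits next to the chloro ester carbon; the quaternary centre forms as a racemate and is removed later.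

**Step 4**
Reactants: 6 methyl 1-chloro-2-icosyl-4-oxocyclobut-2-ene-1-carboxylate
Product: 7 methyl 2-icosyl-4-oxocyclobut-2-ene-1-carboxylate (racemic)
Conditions: Zn dust (1.5 equiv), AcOH, TMEDA, THF, 0 °C; cold work-up, used promptly
Reagents that add atoms: none
Why: Reductive dechlorination of a tertiary α-chloro β-keto ester by zinc with acetic acid as proton source, under the conditions established for 4,4-dichlorocyclobutenones, should leave the enone untouched; the new C–H centre is racemic and is erased on aromatisation.

**Step 5**
Reactants: 8 chloroacetaldehyde dimethyl acetal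
Product: 10 methoxyethyne, via sodium methoxyacetylide 9 (not isolated)
Conditions: NaNH2 (3.1 equiv), liquid NH3, −33 °C; NH3 evaporated; cold H2O/NaCl, −20 °C; distilled into toluene at −78 °C
Reagents that add atoms: none
Why: Base-induced double elimination (methanol, then HCl) from the α-chloro acetal with excess NaNH2 is the established route to alkoxyethynes, the product being held as its sodium acetylide until the aqueous quench; no stereocentre is formed.

**Step 6**
Reactants: 7 methyl 2-icosyl-4-oxocyclobut-2-ene-1-carboxylate; 10 methoxyethyne
Product: 15 methyl 2-hydroxy-6-icosyl-4-methoxybenzoate, via vinylketene 11 (not isolated), via vinylcyclobutenone 12 (not isolated), via dienylketene 13 (not isolated), via cyclohexadienone 14 (not isolated)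
Conditions: 10 (3 equiv), toluene, sealed tube, 80 °C, then 110 °C
Reagents that add atoms: none
Why: Heating opens 7 by four-electron conrotatory electrocyclic ring opening to vinylketene 11, whose ketene carbon (future C2) and α-carbon (future C5) add across methoxyethyne in a [2+2] cycloaddition to give 4-vinylcyclobutenone 12 (bonds C2–C3 and C4–C5); a second four-electron opening gives dienylketene 13, and its thermal six-electron disrotatory electrocyclisation joins the ester-bearing carbon C1 to the ketene carbon C2, closing the only ring as cyclohexadienone 14, which enolises to the phenol. The closest known reaction is the Danheiser benzannulation of cyclobutenones with alkoxyalkynes, which gives resorcinol monoethers of this pattern. No stereocentre remains, since the racemic sp3 centres of 7, 12 and 14 all end as aromatic carbons. Two selectivities are needed: the [2+2] regiochemistry, secured by the polarisation of the ynol ether (its unsubstituted nucleophilic carbon bonds to the electrophilic ketene carbon, so OMe ends at C4, meta to the new OH), and outward rotation of the ester in the opening of 7, which keeps the ketene away from the ester carbonyl and is the expected torquoelectronic preference of an ester placed next to hydrogen. Because the opening is reversible, excess alkyne should drain the outward-rotated ketene into product, and conjugation of the ester with the new diene should let the cascade start at or below 80 °C.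

**Compound list**

1 | 1-bromoicosane | CCCCCCCCCCCCCCCCCCCCBr | starting material
2 | docos-1-yne | CCCCCCCCCCCCCCCCCCCCC#C | intermediate
3 | methyl malonyl chloride (methyl 3-chloro-3-oxopropanoate) | COC(=O)CC(=O)Cl | starting material
4 | methyl 2,2-dichloro-3-chloro-3-oxopropanoate | COC(=O)C(Cl)(Cl)C(=O)Cl | intermediate
5 | chloro(methoxycarbonyl)ketene (methyl 2-chloro-3-oxoprop-2-enoate) | COC(=O)C(Cl)=C=O | intermediate
6 | methyl 1-chloro-2-icosyl-4-oxocyclobut-2-ene-1-carboxylate (racemic) | COC(=O)C1(Cl)C(=O)C=C1CCCCCCCCCCCCCCCCCCCC | intermediate
7 | methyl 2-icosyl-4-oxocyclobut-2-ene-1-carboxylate (racemic) | COC(=O)C1C(=O)C=C1CCCCCCCCCCCCCCCCCCCC | intermediate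
8 | chloroacetaldehyde dimethyl acetal (2-chloro-1,1-dimethoxyethane) | COC(CCl)OC | starting material
9 | sodium methoxyacetylide | COC#[C-].[Na+] | intermediate
10 | methoxyethyne | COC#C | intermediate
11 | methyl (2E)-3-icosyl-5-oxopenta-2,4-dienoate (vinylketene) | COC(=O)/C=C(/C=C=O)CCCCCCCCCCCCCCCCCCCC | intermediate
12 | methyl (2E)-3-(2-methoxy-4-oxocyclobut-2-en-1-yl)tricos-2-enoate (racemic) | COC1=CC(=O)C1/C(CCCCCCCCCCCCCCCCCCCC)=C/C(=O)OC | intermediate
13 | methyl (2E,4E)-3-icosyl-5-methoxy-7-oxohepta-2,4,6-trienoate (dienylketene) | O=C=C/C(OC)=C\C(CCCCCCCCCCCCCCCCCCCC)=C\C(=O)OC | intermediate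
14 | methyl 6-icosyl-4-methoxy-2-oxocyclohexa-3,5-diene-1-carboxylate (racemic) | COC(=O)C1C(=O)C=C(OC)C=C1CCCCCCCCCCCCCCCCCCCC | intermediate
15 | methyl 2-hydroxy-6-icosyl-4-methoxybenzoate | CCCCCCCCCCCCCCCCCCCCc1cc(OC)cc(O)c1C(=O)OC | target

**Step count**

Total: 6 steps. Longest linear sequence: 4 steps (steps 1, 3, 4, 6; the branch through step 2 is equally long).

**Steps most likely to fail**

1. Step 6. The ester may rotate inward during ring opening of 7, so that the ketene closes onto the ester carbonyl (an oxa-six-electron closure to a 2-pyranone), or the ketene may dimerise faster than the alkyne captures it. The fallback abandons the pericyclic ring construction for a classical condensation route; it sets out from 1 and comes back at 15.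
   - 1 is converted with Mg turnings in THF into icosylmagnesium bromide F1, which is formylated with DMF and hydrolysed (aqueous HCl) to henicosanal F2.
   - Wittig olefination with 1-(triphenylphosphoranylidene)propan-2-one (toluene, 90 °C) should give (E)-tetracos-3-en-2-one F3.
   - Michael addition of dimethyl malonate (NaOMe, MeOH, reflux) followed in the same pot by Claisen-type ring closure should give methyl 6-icosyl-2,4-dioxocyclohexane-1-carboxylate F4 (racemic, enolised).
   - Bromination–dehydrobromination (Br2, DMF, 0 °C then 80 °C) should aromatise it to methyl 2,4-dihydroxy-6-icosylbenzoate F5.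
   - MeI (1.05 equiv) with K2CO3 in acetone should methylate only the 4-hydroxyl, the 2-hydroxyl being held in a hydrogen bond to the ester, which gives 15.

2. Step 3. Addition of an ester-bearing chloroketene to an unactivated terminal alkyne is argued by analogy with dichloroketene and is not an established case. Self-condensation of 5, or its hetero-[4+2] mode through the ester carbonyl, may outrun the [2+2] addition, and excess zinc may reduce 6 before isolation. The fallback replaces 5 by dichloroketene and introduces the ester after the ring is made; it sets out from 2 and comes back at 15.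
   - Dichloroketene F6, made in the flask from trichloroacetyl chloride and zinc–copper couple (Et2O/DME), should add to 2 to give 4,4-dichloro-3-icosylcyclobut-2-en-1-one F7.
   - Zn dust with AcOH and TMEDA in EtOH should give 3-icosylcyclobut-2-en-1-one F8.
   - Heating F8 with 10 (toluene, sealed tube, 80 °C) should run the same benzannulation cascade to 3-icosyl-5-methoxyphenol F9.
   - Magnesium-mediated ortho-formylation (MgCl2, Et3N, paraformaldehyde, MeCN, reflux) should favour the position ortho to the hydroxyl and para to the methoxyl, giving 2-hydroxy-6-icosyl-4-methoxybenzaldehyde F10.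
   - Pinnick oxidation (NaClO2, NaH2PO4, 2-methyl-2-butene, t-BuOH/THF/H2O) should give 2-hydroxy-6-icosyl-4-methoxybenzoic acid F11.
   - MeI with KHCO3 in DMF should esterify the carboxylate without touching the hydrogen-bonded phenol, which gives 15.

3. Step 2. The second chlorination may stall, and residual monochloride would give with zinc the unhalogenated ketene, which only dimerises. The fallback changes how the ketene is made; it sets out from 3 and comes back at 5.
   - One equivalent of SO2Cl2 (40 °C) should give cleanly methyl 2-chloro-3-chloro-3-oxopropanoate F12.
   - Slow addition of Et3N to F12 and 2 in refluxing Et2O/hexane should release 5 by dehydrochlorination instead of by reduction, and 5 then adds to 2 as in step 3.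

**Further compounds**

F1 | step 6 | icosylmagnesium bromide | CCCCCCCCCCCCCCCCCCCC[Mg]Br
F2 | step 6 | henicosanal | CCCCCCCCCCCCCCCCCCCCC=O
F3 | step 6 | (E)-tetracos-3-en-2-one | CCCCCCCCCCCCCCCCCCCC/C=C/C(C)=O
F4 | step 6 | methyl 6-icosyl-2,4-dioxocyclohexane-1-carboxylate (racemic, diastereomer and enol mixture) | COC(=O)C1C(=O)CC(=O)CC1CCCCCCCCCCCCCCCCCCCC
F5 | step 6 | methyl 2,4-dihydroxy-6-icosylbenzoate | CCCCCCCCCCCCCCCCCCCCc1cc(O)cc(O)c1C(=O)OC
F6 | step 3 | dichloroketene | ClC(Cl)=C=O
F7 | step 3 | 4,4-dichloro-3-icosylcyclobut-2-en-1-one | O=C1C=C(CCCCCCCCCCCCCCCCCCCC)C1(Cl)Cl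
F8 | step 3 | 3-icosylcyclobut-2-en-1-one | O=C1C=C(CCCCCCCCCCCCCCCCCCCC)C1
F9 | step 3 | 3-icosyl-5-methoxyphenol | CCCCCCCCCCCCCCCCCCCCc1cc(O)cc(OC)c1
F10 | step 3 | 2-hydroxy-6-icosyl-4-methoxybenzaldehyde | CCCCCCCCCCCCCCCCCCCCc1cc(OC)cc(O)c1C=O
F11 | step 3 | 2-hydroxy-6-icosyl-4-methoxybenzoic acid | CCCCCCCCCCCCCCCCCCCCc1cc(OC)cc(O)c1C(=O)O
F12 | step 2 | methyl 2-chloro-3-chloro-3-oxopropanoate | COC(=O)C(Cl)C(=O)Cl
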